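The readings come from a simulation from invented constants; noise was put on by code.

- If the bis adduct is lost by coupling partner + bis adduct → triple product, its loss is first order in c(coupling partner), so that was the concentration I watched. At fixed c(coupling partner) the step is pseudo-first-order.

in all of them: substrate 0.45 M
- Thursday's: coupling partner 0.37 M; run made earlier
- Friday's: coupling partner 0.85 M; run made earlier
- ochre: coupling partner 0.540 M; time 5.0 d
- teal: coupling partner 0.900 M; time 5.0 d
- green: coupling partner 1.12 M; time 5.0 d

| run | time / d | bis adduct / % | single product / % |
|---|---|---|---|
| Thursday's | 0.250 | 10 | 20 |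
| Thursday's | 0.417 | 15 | 15 |
| Thursday's | 0.625 | 18 | 12 |
| Thursday's | 1.04 | 19 | 11 |
| Thursday's | 1.67 | 21 | 9 |
| Thursday's | 2.50 | 21 | 6 |
| Thursday's | 4.00 | 19 | 3 |
| Friday's | 0.250 | 26 | 19 |
| Friday's | 0.417 | 28 | 9 |
| Friday's | 0.625 | 27 | 4 |
| Friday's | 1.04 | 24 | 3 |
| Friday's | 1.67 | 18 | 2 |
| Friday's | 2.50 | 17 | 3 |
| Friday's | 4.00 | 12 | 2 |

(standard deviation of a reading: 1.5 percentage points)

- the earlier runs were read with a standard deviation of 1.5 percentage points
- reactions considered so far: substrate <-> dormant form; substrate + coupling partner -> single product; coupling partner + bis adduct -> triple product; coupling partner -> decomposition product; coupling partner + single product -> bis adduct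

* amount of bis adduct at the end, in percent of the substrate charged, for each flask in turn (ochre, teal, green)

- From Friday's run I read the loss constant of the bis adduct per molar of charged partner, 0.0116 M⁻¹ h⁻¹. It is the logarithm of the peak reading 28 % over the last reading 12 %, divided by the time between them and by the charge.
- Teal is charged with more partner than Friday's run. Friday's last bis adduct reading stood lower than its peak reading, so for teal I took that last reading, 12 % at 4.00 d, as an estimated ceiling.
- For the floor I carried Friday's peak on to 5.0 d at this constant times teal's charge, which gave 8.89 %. I took it as an estimated floor, not a proven one: I expected c(coupling partner) to fall with time, and the constant is a mean over Friday's readings.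
- The forecast gave 17 %, 10 % and 6 % for ochre, teal and green, saying “over-addition goes further”. Its teal value lay inside my bracket.
- The flasks gave 20.5 %, 9.55 % and 4.66 % for ochre, teal and green, so the forecast held, and teal lay inside the bracket.

    substrate ⇌ dormant form (K = 15.3, k = 0.271 h⁻¹)
    substrate + coupling partner → single product (k = 0.459 M⁻¹ h⁻¹)
    coupling partner + bis adduct → triple product (k = 0.163 M⁻¹ h⁻¹)
    coupling partner → decomposition product (k = 6.60 × 10⁻⁴ h⁻¹)
    coupling partner + single product → bis adduct (k = 0.500 M⁻¹ h⁻¹)

- In teal the bis adduct's half-life by the step to triple product alone, at charged partner, is 0.20 d, short against 5.0 d. The largest single effect on teal's end value, though not the whole reason, is the path from substrate to dormant form, both ways: with that path taken away, teal ends at 48.8 % instead of 9.55 %. On green, 0.0116 M⁻¹ h⁻¹ from Friday's peak gives 6.71 %, above the flask's 4.66 %, so there the floor failed. Green's partner still stood at 9.1 % of its charge at 5.00 d.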